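A direct plan would build the two isoflavone halves separately and join them last through the C8–O–C4' diaryl ether.
It would make bromide A1, 3-(4-bromophenyl)-8-chloro-7-methoxychromen-4-one, and quinol A2, 5,8-dihydroxy-7-methoxy-3-(4-methoxyphenyl)chromen-4-one, couple them with copper to ether A3, and cleave three methyl ethers with BBr3.
Weak point 1, the persulfate hydroxylation at C8 of a finished isoflavone on the way to A2: such para-hydroxylations tend to stop at low conversion, so the oxygen would be bought on an advanced intermediate.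
Weak point 2, the copper-mediated etherification of A1 with A2: the 8-OH is flanked by O1 and 7-OMe, the quinol is air-sensitive, and the base-labile chromones would sit in hot phosphate at the most valuable point of the route.
Weak point 3, the methyl ether bracket: early O-methylations and a threefold demethylation of A3 at the very end, one of them ortho to the new diaryl ether, would build nothing and put the finished skeleton at risk.

**Retrosynthetic overview**
- The target is cut at O1–C2 and C2–C3 of both pyranone rings (ring C of each isoflavone unit) at once, back to the open bis(2-hydroxydeoxybenzoin) 11. The two aryl–acyl bonds go back to 2-chlororesorcinol (Houben–Hoesch) and to a 2-aryloxyphloroglucinol (Friedel–Crafts), and the C8–O–C4' ether to an SNAr of 2,4,6-trimethoxyphenol on 4-fluorobenzaldehyde.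
- The feature used: C8 of the 5,7-dihydroxy unit (the carbon carrying the ether oxygen, between O1 and 7-OH) and C8 of the chlorinated unit (Cl between O1 and 7-OH) each lie on the mirror plane of a symmetric 2-substituted phloroglucinol or resorcinol. The hindered ether and the chlorine can therefore be in place before any heterocycle exists.
- Order of ring formation: the diaryl ether first (step 1), then the two ketones (steps 4 and 5), then both pyranone rings together in the last step.
- The weak steps are avoided by design: no oxidation of a finished isoflavone, no metal-mediated coupling of a hindered quinol, and the only protecting groups (three methyl ethers) leave at step 3 on a simple nitrile, so the key step gives the unprotected natural product.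

Key step: step 6

Remark: 2,4,6-trimethoxyphenol (1) is taken as a purchasable phenol. The target has no stereocenter, so no configuration has to be set.

Step 1
Reactants: 1 2,4,6-trimethoxyphenol; 2 4-fluorobenzaldehyde
Product: 3 4-(2,4,6-trimethoxyphenoxy)benzaldehyde
Conditions: K2CO3 (1.5 equiv), DMF, 110 °C, 12 h, N2
Reagents that add atoms: none
Why: Nucleophilic aromatic substitution (SNAr, addition–elimination through a Meisenheimer complex stabilised by the para formyl group), in which the electron-rich phenoxide of 1 displaces fluoride at an unhindered carbon despite its two ortho methoxy groups, and exclusion of air protects the oxidisable phenoxide.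

Step 2
Reactants: 3 4-(2,4,6-trimethoxyphenoxy)benzaldehyde
Product: 5 2-[4-(2,4,6-trimethoxyphenoxy)phenyl]acetonitrile, via N-(1-tosylvinyl)formamide 4 (not isolated)
Conditions: TosMIC (1.3 equiv), KOt-Bu (2.5 equiv), DME, −50 → −30 °C, 1 h; then MeOH, reflux, 30 min
Reagents that add atoms: p-toluenesulfonylmethyl isocyanide (TosMIC), Cc1ccc(cc1)S(=O)(=O)C[N+]#[C-]
Why: Van Leusen reductive cyanation, in which the TosMIC anion adds to the aldehyde, the oxazoline opens to the N-formyl vinyl sulfone 4, and methanolysis with loss of methyl formate and sulfinate leaves the one-carbon-homologated nitrile under conditions to which the aryl ethers are inert.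

Step 3
Reactants: 5 2-[4-(2,4,6-trimethoxyphenoxy)phenyl]acetonitrile
Product: 6 2-[4-(2,4,6-trihydroxyphenoxy)phenyl]acetonitrile
Conditions: BBr3 (5 equiv), CH2Cl2, −78 °C → rt, 16 h, N2; then ice–water
Reagents that add atoms: none
Why: Lewis acid cleavage of the three aryl methyl ethers by BBr3 (bromide attack on the methyl group of the boron-complexed ether), which should leave the diaryl ether (no alkyl carbon to attack) and the nitrile untouched and removes all protecting groups on a simple compound.

Step 4
Reactants: 6 2-[4-(2,4,6-trihydroxyphenoxy)phenyl]acetonitrile; 7 (4-hydroxyphenyl)acetic acid (1.05 equiv)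
Product: 8 2-[4-[2,4,6-trihydroxy-3-[2-(4-hydroxyphenyl)acetyl]phenoxy]phenyl]acetonitrile
Conditions: BF3·OEt2 (as medium), 65 °C, 2 h, N2; then 10% aq NaOAc
Reagents that add atoms: none
Why: Friedel–Crafts C-acylation of a phloroglucinol by a free arylacetic acid in BF3·OEt2 (Nencki-type), in which the two open positions of the trihydroxyphenoxy ring of 6 are equivalent by its mirror plane so that only one ketone can form, one equivalent of 7 and the deactivating acyl group stop the reaction at monoacylation, and the nitrile is a spectator toward BF3 in the absence of HCl.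

Step 5
Reactants: 8 2-[4-[2,4,6-trihydroxy-3-[2-(4-hydroxyphenyl)acetyl]phenoxy]phenyl]acetonitrile; 9 2-chlororesorcinol (2-chlorobenzene-1,3-diol, 4 equiv)
Product: 11 1-(3-chloro-2,4-dihydroxyphenyl)-2-[4-[2,4,6-trihydroxy-3-[2-(4-hydroxyphenyl)acetyl]phenoxy]phenyl]ethan-1-one, via ketiminium chloride 10 (not isolated)
Conditions: ZnCl2 (2 equiv), dry HCl gas, Et2O–EtOAc, 0 → 4 °C, 48 h; then H2O, 90 °C, 2 h
Reagents that add atoms: water, O
Why: Houben–Hoesch reaction, in which the nitrilium (imidoyl chloride) formed from the nitrile of 8 attacks C4 of 2-chlororesorcinol (para to one hydroxyl, ortho to the other, C4 and C6 equivalent) and so places chlorine between the two oxygens, while the acylated phloroglucinol ring of 8 is deactivated, Hoesch acylations stop at the monoketone stage, and water hydrolyses ketiminium salt 10 to the ketone.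

Step 6
Reactants: 11 1-(3-chloro-2,4-dihydroxyphenyl)-2-[4-[2,4,6-trihydroxy-3-[2-(4-hydroxyphenyl)acetyl]phenoxy]phenyl]ethan-1-one
Product: 13 Bisoflavolin H, via bis(enaminone) 12 (not isolated)
Conditions: BF3·OEt2 (8 equiv), DMF, 0 → 50 °C; MsCl (6 equiv), DMF, 50 → 70 °C, 3 h; then cold aq NaOAc; MeOH–1 M HCl, 60 °C, 30 min
Reagents that add atoms: N,N-dimethylformamide, CN(C)C=O
Why: Twofold deoxybenzoin-to-isoflavone annulation: BF3 turns both 2-hydroxyaryl ketones into boron chelates and acidifies their benzylic CH2 groups, the iminium salt formed from DMF and MsCl C-formylates each of them to give bis(enaminone) 12, and each pyranone then closes by attack of an ortho hydroxyl on the aminomethylene carbon (O1–C2 bond, 6-endo-trig oxa-Michael addition) and becomes aromatic by loss of dimethylamine. The closest known reaction type is the BF3·OEt2/DMF/MsCl conversion of unprotected polyhydroxydeoxybenzoins into isoflavones, here applied to two ketones of one molecule, so that four bonds and both heterocycles arise in one operation and the product needs no deprotection. No stereocenter is formed (the target is achiral). In the chlororesorcinol half the ketone has a single ortho hydroxyl, so the closure is unambiguous and chlorine must end at C8. In the phloroglucinol half the step needs closure through the hydroxyl flanked by the aryloxy group and not through the unflanked one: the carbonyl should chelate (hydrogen bond and O–BF2–O bridge) the unhindered, unflanked ortho oxygen, which becomes 5-OH, and thereby turn the formylated carbon toward the aryloxy-flanked hydroxyl, in line with the kinetic preference known for 3-alkoxy-2,4,6-trihydroxyphenyl ketones to close to the 8-alkoxy-5,7-dihydroxy pattern. The acidic, non-equilibrating medium and the boron chelate of the product at 5-O/4-C=O should prevent ring opening and Wessely–Moser-type isomerisation to the 6-aryloxy isomer before work-up.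

**Compound list**
1 | 2,4,6-trimethoxyphenol | COc1cc(OC)c(O)c(OC)c1 | starting material
2 | 4-fluorobenzaldehyde | O=Cc1ccc(F)cc1 | starting material
3 | 4-(2,4,6-trimethoxyphenoxy)benzaldehyde | COc1cc(OC)c(Oc2ccc(C=O)cc2)c(OC)c1 | intermediate
4 | N-[1-(4-methylphenyl)sulfonyl-2-[4-(2,4,6-trimethoxyphenoxy)phenyl]ethenyl]formamide (alkene geometry not defined, not isolated) | O=CNC(=Cc1ccc(Oc2c(OC)cc(OC)cc2OC)cc1)S(=O)(=O)c1ccc(C)cc1 | intermediate
5 | 2-[4-(2,4,6-trimethoxyphenoxy)phenyl]acetonitrile | COc1cc(OC)c(Oc2ccc(CC#N)cc2)c(OC)c1 | intermediate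
6 | 2-[4-(2,4,6-trihydroxyphenoxy)phenyl]acetonitrile | N#CCc1ccc(Oc2c(O)cc(O)cc2O)cc1 | intermediate
7 | (4-hydroxyphenyl)acetic acid | OC(=O)Cc1ccc(O)cc1 | starting material
8 | 2-[4-[2,4,6-trihydroxy-3-[2-(4-hydroxyphenyl)acetyl]phenoxy]phenyl]acetonitrile | N#CCc1ccc(Oc2c(O)cc(O)c(C(=O)Cc3ccc(O)cc3)c2O)cc1 | intermediate
9 | 2-chlororesorcinol (2-chlorobenzene-1,3-diol) | Oc1cccc(O)c1Cl | starting material
10 | 1-(3-chloro-2,4-dihydroxyphenyl)-2-[4-[2,4,6-trihydroxy-3-[2-(4-hydroxyphenyl)acetyl]phenoxy]phenyl]ethan-1-iminium chloride (not isolated) | [NH2+]=C(Cc1ccc(Oc2c(O)cc(O)c(C(=O)Cc3ccc(O)cc3)c2O)cc1)c1ccc(O)c(Cl)c1O.[Cl-] | intermediate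
11 | 1-(3-chloro-2,4-dihydroxyphenyl)-2-[4-[2,4,6-trihydroxy-3-[2-(4-hydroxyphenyl)acetyl]phenoxy]phenyl]ethan-1-one | O=C(Cc1ccc(Oc2c(O)cc(O)c(C(=O)Cc3ccc(O)cc3)c2O)cc1)c1ccc(O)c(Cl)c1O | intermediate
12 | 1-(3-chloro-2,4-dihydroxyphenyl)-3-(dimethylamino)-2-[4-[3-[3-(dimethylamino)-2-(4-hydroxyphenyl)prop-2-enoyl]-2,4,6-trihydroxyphenoxy]phenyl]prop-2-en-1-one (alkene geometry not defined, not isolated) | CN(C)C=C(C(=O)c1ccc(O)c(Cl)c1O)c1ccc(Oc2c(O)cc(O)c(C(=O)C(=CN(C)C)c3ccc(O)cc3)c2O)cc1 | intermediate
13 | Bisoflavolin H, 8-[4-(8-chloro-7-hydroxy-4-oxo-4H-chromen-3-yl)phenoxy]-5,7-dihydroxy-3-(4-hydroxyphenyl)-4H-chromen-4-one (achiral) | O=c1c(-c2ccc(Oc3c(O)cc(O)c4c(=O)c(-c5ccc(O)cc5)coc34)cc2)coc2c(Cl)c(O)ccc12 | target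

Total step count: 6. Longest linear sequence: 6 (1 → 3 → 5 → 6 → 8 → 11 → 13).

**Steps most likely to fail**

1. Step 6. The pyranone of the phloroglucinol half may close through the unflanked ortho hydroxyl, or open and reclose, and so give the 6-aryloxy isomer; the second annulation may also stay incomplete. The fallback sets out from 5 and comes back at 13; it fixes which ortho oxygen is free before any ring is closed. Friedel–Crafts acylation of 5 with (4-methoxyphenyl)acetyl chloride and AlCl3 (CH2Cl2, 0 °C → rt) should, through chelation by the new ketone, cleave the more congested ortho methoxy group (the one between the aryloxy and the acyl group). This would give 2-[4-[2-hydroxy-4,6-dimethoxy-3-[2-(4-methoxyphenyl)acetyl]phenoxy]phenyl]acetonitrile F1, whose single free hydroxyl could be located and any isomer removed at this simple stage. A Houben–Hoesch reaction of F1 with 9 as in step 5 would give 1-(3-chloro-2,4-dihydroxyphenyl)-2-[4-[2-hydroxy-4,6-dimethoxy-3-[2-(4-methoxyphenyl)acetyl]phenoxy]phenyl]ethan-1-one F2, in which each ketone has only one free ortho hydroxyl. The same twofold BF3·OEt2/DMF/MsCl annulation would then give 8-[4-(8-chloro-7-hydroxy-4-oxo-4H-chromen-3-yl)phenoxy]-5,7-dimethoxy-3-(4-methoxyphenyl)-4H-chromen-4-one F3, and BBr3 would cleave its three methyl ethers to 13.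

2. Step 5. The nitrilium may attack the chlorine-deactivated resorcinol too slowly, the phloroglucinol ring of a second molecule of 8 may compete (oligomers), and the polyphenol may dissolve poorly in the ethereal medium. The fallback sets out from 8 and comes back at 11; it changes the acyl donor from a nitrilium to a free acid. Hydrolysis of the nitrile (6 M HCl–dioxane, reflux) would give 2-[4-[2,4,6-trihydroxy-3-[2-(4-hydroxyphenyl)acetyl]phenoxy]phenyl]acetic acid F4. Friedel–Crafts acylation of an excess of 9 by this acid in BF3·OEt2 at 80 °C (the reaction type of step 4, with the acylphloroglucinol ring tied up as its boron chelate) would give 11.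

3. Step 4. The phloroglucinol ring may be acylated twice or on oxygen, and the nitrile may be hydrated or attacked by the electron-rich ring in hot BF3·OEt2. The fallback sets out from 5 and comes back at 8; it acylates before the phenols are set free. Friedel–Crafts acylation of 5 with (4-methoxyphenyl)acetyl chloride and SnCl4 (CH2Cl2, −20 °C, mild enough to leave the ethers intact, the two open ring positions again being equivalent) would give 2-[4-[2,4,6-trimethoxy-3-[2-(4-methoxyphenyl)acetyl]phenoxy]phenyl]acetonitrile F5. BBr3 would then cleave all four methyl ethers to 8.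

**Further compounds**
F1 | step 6 | 2-[4-[2-hydroxy-4,6-dimethoxy-3-[2-(4-methoxyphenyl)acetyl]phenoxy]phenyl]acetonitrile | N#CCc1ccc(Oc2c(OC)cc(OC)c(C(=O)Cc3ccc(OC)cc3)c2O)cc1
F2 | step 6 | 1-(3-chloro-2,4-dihydroxyphenyl)-2-[4-[2-hydroxy-4,6-dimethoxy-3-[2-(4-methoxyphenyl)acetyl]phenoxy]phenyl]ethan-1-one | O=C(Cc1ccc(Oc2c(OC)cc(OC)c(C(=O)Cc3ccc(OC)cc3)c2O)cc1)c1ccc(O)c(Cl)c1O
F3 | step 6 | 8-[4-(8-chloro-7-hydroxy-4-oxo-4H-chromen-3-yl)phenoxy]-5,7-dimethoxy-3-(4-methoxyphenyl)-4H-chromen-4-one | COc1ccc(cc1)-c1coc2c(Oc3ccc(cc3)-c3coc4c(Cl)c(O)ccc4c3=O)c(OC)cc(OC)c2c1=O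
F4 | step 5 | 2-[4-[2,4,6-trihydroxy-3-[2-(4-hydroxyphenyl)acetyl]phenoxy]phenyl]acetic acid | OC(=O)Cc1ccc(Oc2c(O)cc(O)c(C(=O)Cc3ccc(O)cc3)c2O)cc1
F5 | step 4 | 2-[4-[2,4,6-trimethoxy-3-[2-(4-methoxyphenyl)acetyl]phenoxy]phenyl]acetonitrile | N#CCc1ccc(Oc2c(OC)cc(OC)c(C(=O)Cc3ccc(OC)cc3)c2OC)cc1
A1 | direct plan | 3-(4-bromophenyl)-8-chloro-7-methoxy-4H-chromen-4-one | COc1ccc2c(c1Cl)occ(-c1ccc(Br)cc1)c2=O
A2 | direct plan | 5,8-dihydroxy-7-methoxy-3-(4-methoxyphenyl)-4H-chromen-4-one | COc1ccc(cc1)-c1coc2c(O)c(OC)cc(O)c2c1=O
A3 | direct plan | 8-[4-(8-chloro-7-methoxy-4-oxo-4H-chromen-3-yl)phenoxy]-5-hydroxy-7-methoxy-3-(4-methoxyphenyl)-4H-chromen-4-one | COc1ccc(cc1)-c1coc2c(Oc3ccc(cc3)-c3coc4c(Cl)c(OC)ccc4c3=O)c(OC)cc(O)c2c1=O
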